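**Plan** (ring carbons of the target cyclohexane: C1 quaternary carbon, C2 CH(CH3), C3, C4 CH2, C5 isopropylidene carbon, C6 CH bearing the propanal chain)
Cuts: the aryl ether O–CH2 bond (Mitsunobu with isofraxidin) and the aldehyde (enol ether homologation of a lactone carbonyl); then the ring bond C4–C5; then C1–C6 (Michael addition) and C1–CH3 (alkylation) on a δ-lactone.
Enabling feature: C5 carries an exocyclic C=C with two identical methyls and its ring neighbour C4 is a bare CH2, so C4H2–C5=C(CH3)2 is one 1,4-addition of H2 away from the diene C4H=C5–C(CH3)=CH2, the signature product of ring-closing enyne metathesis between a vinyl group at C4 and a prop-1-ynyl group on C6; the CH2 given up by C4 formally becomes the second methyl and no alkene geometry has to be set.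
Forward: δ-lactone → C-methylation → Michael addition → transposition of the lactone onto the chain (a temporary six-membered lactone that masks CH2OH and the chain carbonyl and frees C4) → vinyl group → metathesis closes the carbocycle → lactone opened to an enol ether, diene reduced, aryl ether formed, aldehyde released.
Stereochemistry: C2 is bought; C1 and C6 arise together in the Michael step by substrate control (enolate face anti to the C2 methyl, lithium-chelated transition state); nothing later touches them.

Key step: step 8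

Remark: methyl hydrogen (R)-3-methylglutarate (1) and isofraxidin (19) are taken as purchased compounds; the enol ethers 17, 18 and 20 are carried as E/Z mixtures, which is immaterial because both isomers give the same aldehyde.

Step 1
Reactants: 1 methyl hydrogen (R)-3-methylglutarate
Product: 3 (S)-4-methyltetrahydro-2H-pyran-2-one, via (S)-5-hydroxy-3-methylpentanoic acid 2 (not isolated)
Conditions: LiBH4 (2.2 equiv), THF, 0 → 50 °C; then 2 M HCl, rt
Reagents that add atoms: none
Why: Chemoselective hydride reduction followed by lactonization: LiBH4 reduces the methyl ester but not the lithium carboxylate, and acid closes the δ-lactone; the stereocenter is untouched and only its descriptor changes because the ligand ranking changes.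

Step 2
Reactants: 3 (S)-4-methyltetrahydro-2H-pyran-2-one
Product: 5 (3R,4S)-3,4-dimethyltetrahydro-2H-pyran-2-one, via lithium (S)-4-methyl-5,6-dihydro-4H-pyran-2-olate 4 (not isolated)
Conditions: LiN(iPr)2, THF, −78 °C; MeI, −78 → −40 °C
Reagents that add atoms: iodomethane, CI
Why: Lactone enolate alkylation, with methyl expected trans to the C4 methyl; this centre is planarized again in step 4, so its configuration is immaterial.

Step 3
Reactants: 6 but-2-yn-1-ol
Product: 8 tert-butyl (E)-hex-2-en-4-ynoate, via but-2-ynal 7 (not isolated)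
Conditions: MnO2 (excess), Ph3P=CHCO2t-Bu, CH2Cl2, rt
Reagents that add atoms: (tert-butoxycarbonylmethylene)triphenylphosphorane, CC(C)(C)OC(=O)C=P(c1ccccc1)(c1ccccc1)c1ccccc1
Why: Tandem oxidation–Wittig reaction: the volatile ynal is trapped as it forms by the stabilized ylide, which should give the (E)-enoate.

Step 4
Reactants: 5 (3R,4S)-3,4-dimethyltetrahydro-2H-pyran-2-one; 8 tert-butyl (E)-hex-2-en-4-ynoate
Product: 10 tert-butyl (3S)-3-[(3S,4S)-3,4-dimethyl-2-oxotetrahydro-2H-pyran-3-yl]hex-4-ynoate, via lithium (S)-3,4-dimethyl-5,6-dihydro-4H-pyran-2-olate 9 (not isolated)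
Conditions: LiN(iPr)2, THF, −78 °C; then 8, −78 → −40 °C; AcOH quench at −78 °C
Reagents that add atoms: none
Why: Michael addition of a lithium lactone enolate to an enoate: the acceptor should add anti to the C4 methyl (held pseudoaxial by strain with the enolate methyl), which sets quaternary C1, and in the closed lithium-chelated transition state (s-cis ester, synclinal π systems) the rod-like propynyl group lies anti to the lactone carbonyl carbon, which sets C6; the tert-butyl ester disfavours 1,2-addition.

Step 5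
Reactants: 10 tert-butyl (3S)-3-[(3S,4S)-3,4-dimethyl-2-oxotetrahydro-2H-pyran-3-yl]hex-4-ynoate
Product: 12 (4S,5S)-5-[(2S)-4-hydroxybutan-2-yl]-5-methyl-4-(prop-1-yn-1-yl)tetrahydro-2H-pyran-2-one, via tert-butyl (3S,4S,5S)-7-hydroxy-4-(hydroxymethyl)-4,5-dimethyl-3-(prop-1-yn-1-yl)heptanoate 11 (not isolated)
Conditions: LiBH4, THF, 0 °C → rt; H2O; then TsOH·H2O (cat.), toluene, 60 °C
Reagents that add atoms: none
Why: Chemoselective lactone reduction followed by acid-catalysed lactonization: LiBH4 spares the tert-butyl ester, and only the neopentyl hydroxyl can reach it through a six-membered ring, so the lactone moves onto the chain and the C4 hydroxyl is left free.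

Step 6
Reactants: 12 (4S,5S)-5-[(2S)-4-hydroxybutan-2-yl]-5-methyl-4-(prop-1-yn-1-yl)tetrahydro-2H-pyran-2-one
Product: 13 (4S,5S)-5-methyl-5-[(2S)-4-oxobutan-2-yl]-4-(prop-1-yn-1-yl)tetrahydro-2H-pyran-2-one
Conditions: Dess–Martin periodinane, CH2Cl2, rt
Reagents that add atoms: none
Why: Dess–Martin oxidation of the only free primary alcohol; lactone and alkyne are inert and no stereocenter is α to the new aldehyde.

Step 7
Reactants: 13 (4S,5S)-5-methyl-5-[(2S)-4-oxobutan-2-yl]-4-(prop-1-yn-1-yl)tetrahydro-2H-pyran-2-one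
Product: 14 (4S,5S)-5-methyl-5-[(2S)-pent-4-en-2-yl]-4-(prop-1-yn-1-yl)tetrahydro-2H-pyran-2-one
Conditions: Ph3PCH3Br, KN(SiMe3)2, THF, 0 °C; then 13, −78 → 0 °C
Reagents that add atoms: methyltriphenylphosphonium bromide (gives CH2 through its ylide), C[P+](c1ccccc1)(c1ccccc1)c1ccccc1.[Br-]
Why: Wittig methylenation; the aldehyde reacts far faster than the hindered lactone carbonyl at low temperature.

Step 8
Reactants: 14 (4S,5S)-5-methyl-5-[(2S)-pent-4-en-2-yl]-4-(prop-1-yn-1-yl)tetrahydro-2H-pyran-2-one
Product: 15 (4aS,8S,8aS)-8,8a-dimethyl-5-(prop-1-en-2-yl)-1,4,4a,7,8,8a-hexahydro-3H-isochromen-3-one (trans-fused)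
Conditions: second-generation Grubbs catalyst RuCl2(=CHPh)(PCy3)(H2IMes) (5 mol%), toluene (0.01 M), 80 °C
Reagents that add atoms: none
Why: The Ru benzylidene exchanges onto the terminal vinyl group to give a Ru alkylidene at C4, which adds intramolecularly across the C5≡C triple bond (ruthenacyclobutene, then ring opening) so that C4=C5 is formed and the metal moves to the methyl-bearing alkyne carbon; methylene transfer from the vinyl group of the next substrate molecule releases the 1,3-diene and regenerates the C4 alkylidene. The closest known reaction type is ring-closing enyne metathesis of 1,7-enynes with internal alkynes to 1-(1-methylvinyl)cyclohexenes. The six-membered carbocycle closes in the exo mode (the methyl-bearing alkyne carbon stays outside the ring) and ends up trans-fused to the δ-lactone. No stereocenter is formed; C1, C2 and C6 are spectators and none is acidic or metal-bound in the cycle. The step needs exo over endo closure and cyclization over intermolecular metathesis: the methyl cap on the alkyne blocks the yne-first pathway, the quaternary C1 and the lactone ring hold the vinyl arm and the alkynyl arm gauche (both equatorial on the lactone), and dilution does the rest.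

Step 9
Reactants: 15 (4aS,8S,8aS)-8,8a-dimethyl-5-(prop-1-en-2-yl)-1,4,4a,7,8,8a-hexahydro-3H-isochromen-3-one
Product: 16 (4aS,8S,8aS)-8,8a-dimethyl-5-(prop-1-en-2-yl)-3,4,4a,7,8,8a-hexahydro-1H-isochromen-3-ol (anomer mixture)
Conditions: i-Bu2AlH (1.1 equiv), CH2Cl2, −78 °C; then H2O
Reagents that add atoms: none
Why: Half-reduction of a lactone to the lactol at low temperature; the diene is inert to the hydride.

Step 10
Reactants: 16 (4aS,8S,8aS)-8,8a-dimethyl-5-(prop-1-en-2-yl)-3,4,4a,7,8,8a-hexahydro-1H-isochromen-3-ol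
Product: 17 [(1S,2S,6S)-2-(3-methoxyprop-2-en-1-yl)-1,6-dimethyl-3-(prop-1-en-2-yl)cyclohex-3-en-1-yl]methanol
Conditions: MeOCH2PPh3Cl, KN(SiMe3)2, THF, 0 °C; then 16, 0 °C → rt
Reagents that add atoms: (methoxymethyl)triphenylphosphonium chloride, COC[P+](c1ccccc1)(c1ccccc1)c1ccccc1.[Cl-]
Why: Wittig reaction on the open hydroxy aldehyde form of the lactol: it adds the last chain carbon as an enol ether (masked aldehyde) and at the same stroke releases the neopentyl alcohol from the temporary ring.

Step 11
Reactants: 17 [(1S,2S,6S)-2-(3-methoxyprop-2-en-1-yl)-1,6-dimethyl-3-(prop-1-en-2-yl)cyclohex-3-en-1-yl]methanol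
Product: 18 [(1S,2S,6S)-2-(3-methoxyprop-2-en-1-yl)-1,6-dimethyl-3-(propan-2-ylidene)cyclohexyl]methanol
Conditions: (η6-naphthalene)Cr(CO)3 (20 mol%), H2 (10 atm), THF, 45 °C
Reagents that add atoms: none
Why: 1,4-Hydrogenation of a conjugated diene on a Cr(CO)3 fragment: only the s-cis diene binds, hydrogen goes to its two termini (C4 and the exocyclic CH2), and the tetrasubstituted C5=C(CH3)2 product and the isolated enol ether cannot bind and are not reduced; with the chain on C6 now free to stand axial the s-cis form is accessible, and no stereocenter or alkene geometry is at stake.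

Step 12
Reactants: 18 [(1S,2S,6S)-2-(3-methoxyprop-2-en-1-yl)-1,6-dimethyl-3-(propan-2-ylidene)cyclohexyl]methanol; 19 isofraxidin (7-hydroxy-6,8-dimethoxy-2H-chromen-2-one)
Product: 20 6,8-dimethoxy-7-{[(1S,2S,6S)-2-(3-methoxyprop-2-en-1-yl)-1,6-dimethyl-3-(propan-2-ylidene)cyclohexyl]methoxy}-2H-chromen-2-one
Conditions: Bu3P=CHCN (2 equiv), toluene, 110 °C
Reagents that add atoms: none
Why: Mitsunobu etherification with the acidic phenol: the neopentyl alkoxyphosphonium ion has no β-hydrogen, so slow SN2 at CH2 can be forced thermally without elimination, and the enol ether keeps the aldehyde away from the phosphorane.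

Step 13
Reactants: 20 6,8-dimethoxy-7-{[(1S,2S,6S)-2-(3-methoxyprop-2-en-1-yl)-1,6-dimethyl-3-(propan-2-ylidene)cyclohexyl]methoxy}-2H-chromen-2-one
Product: 21 3-[(1S,2S,3S)-2-{[(6,8-dimethoxy-2-oxo-2H-chromen-7-yl)oxy]methyl}-2,3-dimethyl-6-(propan-2-ylidene)cyclohexyl]propanal (CNP0213227.1)
Conditions: 0.5 M HCl, THF–H2O, 0 °C → rt (short contact)
Reagents that add atoms: water, O
Why: Acid-catalysed enol ether hydrolysis, which should be far faster than protonation of the tetrasubstituted alkene or of the coumarin; C6 is not α to the aldehyde and cannot epimerize.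

**Compound list**
1 | methyl hydrogen (R)-3-methylglutarate | COC(=O)C[C@H](C)CC(=O)O | starting material
2 | (S)-5-hydroxy-3-methylpentanoic acid (not isolated) | OCC[C@H](C)CC(=O)O | intermediate
3 | (S)-4-methyltetrahydro-2H-pyran-2-one | O=C1OCC[C@H](C)C1 | intermediate
4 | lithium (S)-4-methyl-5,6-dihydro-4H-pyran-2-olate (not isolated) | [Li]OC1=C[C@@H](C)CCO1 | intermediate
5 | (3R,4S)-3,4-dimethyltetrahydro-2H-pyran-2-one (trans) | O=C1OCC[C@H](C)[C@H]1C | intermediate
6 | but-2-yn-1-ol | CC#CCO | starting material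
7 | but-2-ynal (not isolated) | CC#CC=O | intermediate
8 | tert-butyl (E)-hex-2-en-4-ynoate | CC#C/C=C/C(=O)OC(C)(C)C | intermediate
9 | lithium (S)-3,4-dimethyl-5,6-dihydro-4H-pyran-2-olate (not isolated) | [Li]OC1=C(C)[C@@H](C)CCO1 | intermediate
10 | tert-butyl (3S)-3-[(3S,4S)-3,4-dimethyl-2-oxotetrahydro-2H-pyran-3-yl]hex-4-ynoate | O=C1OCC[C@H](C)[C@@]1(C)[C@H](C#CC)CC(=O)OC(C)(C)C | intermediate
11 | tert-butyl (3S,4S,5S)-7-hydroxy-4-(hydroxymethyl)-4,5-dimethyl-3-(prop-1-yn-1-yl)heptanoate (not isolated) | OC[C@@](C)([C@@H](C)CCO)[C@H](C#CC)CC(=O)OC(C)(C)C | intermediate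
12 | (4S,5S)-5-[(2S)-4-hydroxybutan-2-yl]-5-methyl-4-(prop-1-yn-1-yl)tetrahydro-2H-pyran-2-one | O=C1C[C@@H](C#CC)[C@](C)([C@@H](C)CCO)CO1 | intermediate
13 | (4S,5S)-5-methyl-5-[(2S)-4-oxobutan-2-yl]-4-(prop-1-yn-1-yl)tetrahydro-2H-pyran-2-one | O=C1C[C@@H](C#CC)[C@](C)([C@@H](C)CC=O)CO1 | intermediate
14 | (4S,5S)-5-methyl-5-[(2S)-pent-4-en-2-yl]-4-(prop-1-yn-1-yl)tetrahydro-2H-pyran-2-one | O=C1C[C@@H](C#CC)[C@](C)([C@@H](C)CC=C)CO1 | intermediate
15 | (4aS,8S,8aS)-8,8a-dimethyl-5-(prop-1-en-2-yl)-1,4,4a,7,8,8a-hexahydro-3H-isochromen-3-one | O=C1C[C@H]2C(C(C)=C)=CC[C@H](C)[C@]2(C)CO1 | intermediate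
16 | (4aS,8S,8aS)-8,8a-dimethyl-5-(prop-1-en-2-yl)-3,4,4a,7,8,8a-hexahydro-1H-isochromen-3-ol (anomer mixture) | OC1C[C@H]2C(C(C)=C)=CC[C@H](C)[C@]2(C)CO1 | intermediate
17 | [(1S,2S,6S)-2-(3-methoxyprop-2-en-1-yl)-1,6-dimethyl-3-(prop-1-en-2-yl)cyclohex-3-en-1-yl]methanol (E/Z enol ether) | OC[C@@]1(C)[C@@H](C)CC=C(C(C)=C)[C@@H]1CC=COC | intermediate
18 | [(1S,2S,6S)-2-(3-methoxyprop-2-en-1-yl)-1,6-dimethyl-3-(propan-2-ylidene)cyclohexyl]methanol (E/Z enol ether) | OC[C@@]1(C)[C@@H](C)CCC(=C(C)C)[C@@H]1CC=COC | intermediate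
19 | isofraxidin (7-hydroxy-6,8-dimethoxy-2H-chromen-2-one) | COc1cc2ccc(=O)oc2c(OC)c1O | starting material
20 | 6,8-dimethoxy-7-{[(1S,2S,6S)-2-(3-methoxyprop-2-en-1-yl)-1,6-dimethyl-3-(propan-2-ylidene)cyclohexyl]methoxy}-2H-chromen-2-one (E/Z enol ether) | COc1cc2ccc(=O)oc2c(OC)c1OC[C@@]1(C)[C@@H](C)CCC(=C(C)C)[C@@H]1CC=COC | intermediate
21 | 3-[(1S,2S,3S)-2-{[(6,8-dimethoxy-2-oxo-2H-chromen-7-yl)oxy]methyl}-2,3-dimethyl-6-(propan-2-ylidene)cyclohexyl]propanal | COc1cc2ccc(=O)oc2c(OC)c1OC[C@@]1(C)[C@@H](C)CCC(=C(C)C)[C@@H]1CCC=O | target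

**Step count**
Total: 13 steps. Longest linear sequence: 12 steps (1 → 21 through steps 1, 2 and 4–13); step 3 is a one-step side branch.

**Steps most likely to fail**

Step 4 (Michael addition). The enolate may attack the alkyne terminus (1,6-addition), may take a proton from the acceptor, or may react outside the closed chelated transition state, so that C6 forms with poor facial selectivity. The fallback sets out from 5 and returns at 12, and makes the C1–C6 bond by a [3,3] shift instead. Lactone 5 is O-ethylated (Et3O+ BF4−, CH2Cl2) and treated with NaOEt to give the cyclic orthoester 2,2-diethoxy-3,4-dimethyltetrahydro-2H-pyran F1. Ester 8 is reduced (i-Bu2AlH, CH2Cl2, −78 °C → 0 °C) to (E)-hex-2-en-4-yn-1-ol F2. Heating F1 with F2 and catalytic propionic acid (xylene, 140 °C) should form the mixed ketene acetal and rearrange it through a chair transition state (Johnson–Claisen) on the face anti to the C4 methyl. This would give 3-(hex-1-en-4-yn-3-yl)-3,4-dimethyltetrahydro-2H-pyran-2-one F3, the (E)-alkene geometry being translated into the C6 configuration. Hydroboration of the vinyl group (9-BBN, THF; NaBO3) gives 3-(1-hydroxyhex-4-yn-3-yl)-3,4-dimethyltetrahydro-2H-pyran-2-one F4. Oxidation (TEMPO, PhI(OAc)2, MeCN–H2O) gives 3-(3,4-dimethyl-2-oxotetrahydro-2H-pyran-3-yl)hex-4-ynoic acid F5. LiBH4 (the carboxylate is not reduced) followed by acid then closes lactone 12.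

Step 12 (aryl ether). Displacement of the neopentyl alkoxyphosphonium ion by the di-ortho-substituted phenoxide may be too slow, so that the activated alcohol decomposes or the phenol is consumed otherwise. The fallback sets out from 18 and returns at 20, with the roles of activation reversed. Alcohol 18 is converted (Tf2O, 2,6-lutidine, CH2Cl2, −78 °C) into [(1S,2S,6S)-2-(3-methoxyprop-2-en-1-yl)-1,6-dimethyl-3-(propan-2-ylidene)cyclohexyl]methyl trifluoromethanesulfonate F6. The crude triflate is then displaced by the caesium phenoxide of 19 (Cs2CO3, DMF, 50 °C) in a plain SN2 reaction to give 20.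

Step 11 (1,4-hydrogenation). The diene may fail to reach the s-cis geometry on chromium, or hydrogen may add 1,2, or the diene may isomerize before reduction. The fallback sets out from 17 and returns at 18: dissolving-metal reduction (Li, liquid NH3, t-BuOH, THF, −78 °C) protonates the diene radical anion at its two termini and should give the same tetrasubstituted alkene; enol ether and alkoxide are inert, and no new compound is made.

**Further compounds**
F1 | step 4 | 2,2-diethoxy-3,4-dimethyltetrahydro-2H-pyran (trans, 4S) | CCOC1(OCC)OCC[C@H](C)[C@H]1C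
F2 | step 4 | (E)-hex-2-en-4-yn-1-ol | CC#C/C=C/CO
F3 | step 4 | 3-(hex-1-en-4-yn-3-yl)-3,4-dimethyltetrahydro-2H-pyran-2-one (C1, C2, C6 as in the target) | O=C1OCC[C@H](C)[C@@]1(C)[C@H](C#CC)C=C
F4 | step 4 | 3-(1-hydroxyhex-4-yn-3-yl)-3,4-dimethyltetrahydro-2H-pyran-2-one (C1, C2, C6 as in the target) | O=C1OCC[C@H](C)[C@@]1(C)[C@H](C#CC)CCO
F5 | step 4 | 3-(3,4-dimethyl-2-oxotetrahydro-2H-pyran-3-yl)hex-4-ynoic acid (C1, C2, C6 as in the target) | O=C1OCC[C@H](C)[C@@]1(C)[C@H](C#CC)CC(=O)O
F6 | step 12 | [(1S,2S,6S)-2-(3-methoxyprop-2-en-1-yl)-1,6-dimethyl-3-(propan-2-ylidene)cyclohexyl]methyl trifluoromethanesulfonate | O=S(=O)(OC[C@@]1(C)[C@@H](C)CCC(=C(C)C)[C@@H]1CC=COC)C(F)(F)F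
F0 | step 11 | none | none
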